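A closed flask keeps its charge: starting material that leaves is shared among whatever takes it, so its loss can be split by what that loss answers to.

| flask | starting material | partner | time |
|---|---|---|---|
| eta | 0.0800 M | 0.160 M |  |
| gamma | 0.0800 M | 0.320 M |  |
| epsilon | 0.160 M | 0.160 M |  |
| delta | 0.0260 M | 0.0800 M | 5.1 min |

- eta run (time / min: [starting material] / M): 0.39: 0.0705; 1.2: 0.0563; 2.3: 0.0418; 3.6: 0.0341; 5.1: 0.0279
- gamma run (time / min: [starting material] / M): 0.39: 0.0657; 1.2: 0.0451; 2.3: 0.0302; 3.6: 0.0235; 5.1: 0.0196
- epsilon run (time / min: [starting material] / M): 0.39: 0.1395; 1.2: 0.1067; 2.3: 0.0837; 3.6: 0.0668; 5.1: 0.0577

(readings scatter by 0.001 M)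

1. how the opening rate goes with [starting material] round the charge of the eta run: the exponent of the rate at two percent of starting material gone to target (one fixed amount of target, the same in the runs compared)
2. how the opening rate goes with [partner] round the charge of the eta run: the exponent of the rate at two percent of starting material gone to target
3. starting material in the delta run at 5.1 min, as a share of the starting material charged

- Overall: starting material + partner -> target.
- Constant volume, constant temperature.
- An order is taken over about fifteen percent of the charge, up and down.

Up to the first reading, the eta run loses 0.324 min⁻¹ of its starting material. The gamma run, with the same starting material and twice the partner, loses 0.505 min⁻¹. The eta figure is read with a scatter near 0.0364 min⁻¹. The loss grew less than the partner did, so this reckoning splits it. The partner constant, the rise in loss per molar of partner, is 1.13 M⁻¹ min⁻¹, which leaves 0.143 min⁻¹ of the eta loss not going with the partner.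

If the partner-linked part makes the target, the partner order is one. The epsilon run, with twice the starting material of the eta run and the same partner, loses 0.352 min⁻¹ against 0.324 min⁻¹, so this reckoning takes the starting-material order as one too.

In the delta run, with the partner held at its charge, the partner constant gives a time of 11.1 min. By 5.1 min this reckoning has 63.1% of the starting material left on that loss by itself, and 30.4% with the eta run's partner-free loss added. This reckoning commits to the middle, 46.8%.

The forecast gives a starting-material order of 1.05, a partner order of 0.65 and 46% left in the delta run, calling the partner's effect “suggesting saturation”, and so parts from this reckoning on the partner order.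

The flask gives a starting-material order of 1.0, a partner order of 1.0 and 45.0% left in the delta run.

    starting material + partner ⇌ target + by-product (1.404 M⁻¹ min⁻¹, 3.558 M⁻¹ min⁻¹)
    2 starting material → homo dimer (0.3534 M⁻¹ min⁻¹)
    starting material → decomposed substrate (0.04770 min⁻¹)

The target's opening rate in the gamma run is 2.0 times that of the eta run, both taken where the same amount has been made, while the loss read up to the first reading rose 1.56 times. At the eta charge the partner constant gives 0.0145 M min⁻¹ of target, against 0.017 M min⁻¹ where two percent of the eta run's starting material has turned. At the epsilon charge it gives 0.0289 M min⁻¹, against 0.035 M min⁻¹ where the same amount has been made.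

All runs were computed on assumed constants, noise included.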